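Take a stirred flask in which one step sets acid free and fast balances catch that acid, and follow one ratio through it.

electrophile 0.50 mM; nucleophile 2.00 equiv; gas 0.056 mM (held); time 1.0 min

    electrophile + nucleophile → acid set free + product (k1 = 16.1 M⁻¹ s⁻¹)
    nucleophile + acid set free ⇌ protonated nucleophile, settled at all times (K2 = 1.0 × 10⁵ M⁻¹)
    acid set free + free base ⇌ salt of the base, settled at all times (K3 = 41000 M⁻¹)
    acid set free + free base ⇌ idle adduct, settled at all times (K4 = 2.4 × 10⁶ M⁻¹)
    gas ⇌ free base, rate k5*(csat - [free base]) (k5 = 10.0 s⁻¹, csat = 0.056 mM)

- what is said of acid set free includes idle adduct
- at the start none of free base is dissolved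
- run time (flask): 1.0 min

* part of the electrophile that has reacted at 1.0 min
* share of the unused nucleophile that is free and not bound as protonated nucleophile, at 1.0 min

The first step spends one electrophile and one nucleophile per event, so their difference, the gap, stays constant while that step is the one loss. The electrophile, charged at less than the nucleophile, is the limiting reagent.

Per unit of itself, electrophile falls at k·c(nucleophile) and nucleophile at k·c(electrophile). The logarithm of their ratio therefore climbs at k times the gap, a straight line in time.

gap = 1.00 mM − 0.50 mM = 0.500 mM

τ = 1/(16.1 M⁻¹ s⁻¹ × gap) = 2.07 min

ln[c(nucleophile)/c(electrophile)] = ln(2.00) + t/τ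

This τ, the time in which the logarithm of the ratio climbs by one unit, is the gap time. After 1.0 min:

ratio = 2.00 × exp(1.0 min/τ) = 3.24

c(electrophile) = gap/(ratio − 1) = 0.223 mM

My reckoning thus gives 55.4 % reacted. It counts every unused nucleophile as free, so it stops short of the second question.

The forecast says 53 % reacted and 88 % free, on the ground that “the free base stays near saturation and takes up most of the released acid as idle adduct”. Its reacted part lies below mine.

The flask gives 53.2 % reacted and 88.4 % free, both within the forecast's margin. In the flask, the first step ran throughout, with half of its turnover up to 1.0 min done by 0.356 min, while free base stood at 0.0558 mM. By 1.00 min the flask held 0.176 mM idle adduct and 0.0853 mM protonated nucleophile. Free nucleophile over electrophile then read 2.77, against 3.24 from the gap time. In the neighbour flask with 5.00 equiv of nucleophile, the gap time is 0.518 min, which gives 88.0 % reacted, and that flask reached 86.0 %.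

(The constants were set for the occasion; no experiment stands behind them.)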